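A small charge of G, 0.025 M, is doubled from flask to flask up to 0.20 M, and [G.J] at the end of each run is wanted.

the same everywhere: X 12 mM (held); time 10 min
- Sunday's: G 0.025 M
- Monday's: G 0.050 M
- Thursday's: G 0.10 M
- Wednesday's: G 0.20 M

    G + J → G.J, rate k1*[G]^2*[J]^0.5 (k1 = 19.4 M⁻¹·⁵ min⁻¹)
    G.J ⇌ Q (K2 = 13, k2 = 0.455 min⁻¹)
    X ⇌ J, rate k3*(csat - [J]) (k3 = 0.299 min⁻¹, csat = 12 mM)
    G + G.J → G.G.J (k4 = 5.07 M⁻¹ min⁻¹)

- percentages count the G that a species holds: one G.G.J counts as two
- at the start none of J is dissolved
- "hardly changes" means that all values lie within two and a half points (for a concentration: within two and a half percent of the largest)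
- run time (Sunday's): 10 min

1. [G.J] at the end for Sunday's, Monday's, Thursday's, Wednesday's, in this order
2. how that number moves from the first to the last of them (rises all the way / falls all the way / rises, then falls / falls, then rises / hardly changes)

Can the gas X keep up with each charge? Sunday's charge gives D = 0.370, where D is the demand ratio, the uptake of J by G at the saturation concentration csat over the transfer into a flask empty of J. D goes with the square of the charge, so its logarithm climbs from −0.432 by 0.602 per doubling: Monday's has 1.48, Thursday's 5.92 and Wednesday's 23.7.

What does J do then? Where uptake balances transfer at large D, J sits near csat over the square of D, and for Wednesday's charge that is 2.14 × 10⁻⁵ M. In Wednesday's flask transfer, at its ceiling of 0.00359 M min⁻¹, is then the rate-limiting step, so this reckoning feeds G.J at the smaller of demand and ceiling.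

Does G.J lag behind that feed or follow it? Its two drains, to Q and to G.G.J, give a half-life of 1.19 min in Sunday's flask, shorter than the run. G.J is therefore reckoned as a quasi-steady intermediate, at feed over drain. With G at its charge, demand taken at csat and no return from Q, the row reckons to 0.00228 M, 0.00506 M, 0.00373 M and 0.00244 M, which rises, then falls, with its peak at Monday's.

The forecast gives 0.0016 M, 0.0033 M, 0.0046 M and 0.0032 M, rises, then falls, on the ground that formation "is capped by how fast J can dissolve", and its peak stands at Thursday's, not at Monday's as in this reckoning.

The flasks give 0.00134 M, 0.00277 M, 0.00424 M and 0.00323 M, rises, then falls, with the turn read at a charge of 0.11 M.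

At the end of Sunday's run, G at 68.9% of its charge brings D to 0.176, and J, at 0.00934 M, is made 1.43 times faster than it is used, each step taken net. At the end of Wednesday's run, G at 71.0% of its charge brings D to 12.0, so csat over its square is 8.39 × 10⁻⁵ M, and J stands at 8.22 × 10⁻⁵ M.

All constants were set for the occasion; what happens was integrated by code.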